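I decided to reckon this flask by the nucleophile it loses.

| setting | violet | grey | flask |
|---|---|---|---|
| electrophile | 0.20 M | 0.10 M | 0.20 M |
| nucleophile | 0.20 M | 0.20 M | 0.200 M |
| free base | 0.22 M | 0.22 M | 0.220 M |
| scavenger | 0.30 M | 0.30 M | 0.300 M |
| remark | the very flask that is asked about, followed so far | run made earlier |  |
| time |  |  | 12 h |

- violet (time / h: electrophile / %, product / %): 1.33: 19.7, 77.8; 2.50: 13.9, 86.1; 4.00: 11.9, 91.3; 5.00: 8.6, 90.2; 6.00: 9.6, 89.9
- grey (time / h: electrophile / %, product / %): 2.50: 1.5, 100.3; 5.00: 0.5, 100.2; 8.00: 0, 99.6; 10.0: 0.9, 99.5; 12.0: 0.5, 100.8

(each reading ± 1 percentage point)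

- part of the electrophile that has reacted at 12 h
- share of the unused nucleophile that is free and not bound as protonated nucleophile, at 12 h

Violet had equal charges, so the electrophile left equals the nucleophile lost plus the nucleophile left. Grey, with twice the nucleophile per electrophile, read 100.8% product at 12.0 h, so I saw no side exit for the electrophile.

From above: the first violet reading gave a second-order constant of 15.3 /M/h, and this leak-free law leaves 2.65% of the electrophile at 12 h. It leaves 5.16% at 6.00 h, yet the last three violet readings average 10.0%. I charged that excess to lost nucleophile, which lowered the ceiling on c to 95.2%.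

From below: taking the electrophile as unable to rise, I put c at 90.0% or more. Violet product stayed flat within the scatter, so I took the nucleophile left there as below 1 percentage point of its charge and read 9.53% as the leak, the share of charged nucleophile that never became product. The reach, one minus the leak times charged nucleophile over charged electrophile, gave c of 90.5%. Free base and scavenger together were charged above the electrophile, so I guessed fr near 100%.

The forecast, at 93% and 30%, put c inside my bracket and held that “about 30–40% of the remaining nucleophile is free”.

The flask gave 91.3% and >99.9%.

    nucleophile + acid set free ⇌ protonated nucleophile, settled at all times (K = 87.0 /M)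
    electrophile + nucleophile → acid set free + product (k = 28.0 /M/h)
    electrophile + acid set free ⇌ idle adduct, settled at all times (K = 22.0 /M)
    acid set free + free base ⇌ salt of the base (K = 1.50 × 10⁵ /M, k = 31.0 /M/h)
    2 nucleophile → homo dimer (k = 2.00 /M/h)
    acid set free + scavenger → scavenged by-product (k = 48.0 /M/h)

At 12.0 h the flask held 0.032% of its nucleophile, the limiting reagent, and 0.00867 M homo dimer, two nucleophile each, or 8.67% of the charge. For the neighbour flask with 0.050 M nucleophile I reckoned, by the same leak, a reach of 22.6%. It gave 24.6%, with 0% nucleophile and 75% electrophile left. Its homo dimer stood at 4.31 × 10⁻⁴ M, which holds 1.72% of its nucleophile charge.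

The readings were computed from invented constants; scatter was added.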